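**Retrosynthetic overview**
1. The strategy rests on C2 and C4 of the pentan-3-one linker. Each is a CH(CH3) carbon α to the C3 ketone and bonded to C2 of a 4H-pyran-4-one ring, so it is base-labile, yet its radical is delocalised over C2=C3–C4=O of that ring.
2. Key disconnection: the C3(=O)–C4 bond. It gives acyl chloride 16 (pentyl pyranone, ring A, C2 centre from the Roche ester) and racemic 1-chloroethyl pyranone 23 (ring B), joined by a base-free nickel-catalysed enantioconvergent reductive acyl coupling.
3. Acyl chloride 16: Roche ester → β-diketone 7 → dianion acylation → triketone 11 → cyclodehydration (closes ring A) → desilylation → oxidation to the acid → chlorination.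
4. Chloride 23: pentan-3-one and propanoic acid in polyphosphoric acid close ring B in one step (20); lateral hydroxylation and chlorination follow.
5. Ring order: ring A on the chiral chain, ring B separately, the two finished rings joined last without any ring closure.

Key step: step 15

Remark: the bis(oxazoline) antipode that gives the 4R centre with a pyranonyl chloride cannot be assigned with certainty by analogy, so it is assumed to be fixed by running step 15 once with each antipode.

**Step 1**
Reactants: 1 methyl (S)-3-hydroxy-2-methylpropanoate (Roche ester)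
Product: 2 methyl (S)-3-[(tert-butyldimethylsilyl)oxy]-2-methylpropanoate
Conditions: t-BuMe2SiCl, imidazole, CH2Cl2, 0 °C → rt
Reagents that add atoms: tert-butyldimethylsilyl chloride, CC(C)(C)[Si](C)(C)Cl
Why: Imidazole-promoted silylation of the primary alcohol, which does not involve the stereocentre and gives an ether stable to the hydride, amide-base and oxidation steps that follow.

**Step 2**
Reactants: 2 methyl (S)-3-[(tert-butyldimethylsilyl)oxy]-2-methylpropanoate
Product: 3 (S)-3-[(tert-butyldimethylsilyl)oxy]-2-methylpropanal
Conditions: i-Bu2AlH (1.05 equiv), CH2Cl2, −78 °C; MeOH, then aq. KNaC4H4O6; crude aldehyde used at once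
Reagents that add atoms: none
Why: Partial reduction of the methyl ester, in which the aluminium hemiacetal persists at −78 °C until the quench, should give the aldehyde with the α-centre intact provided it is not stored or chromatographed.

**Step 3**
Reactants: 3 (S)-3-[(tert-butyldimethylsilyl)oxy]-2-methylpropanal; 4 pentan-3-one
Product: 6 (6S)-7-[(tert-butyldimethylsilyl)oxy]-5-hydroxy-4,6-dimethylheptan-3-one as a C4/C5 diastereomer mixture, via lithium enolate of pentan-3-one 5 (not isolated)
Conditions: 4 (1.3 equiv), LiN(i-Pr)2, THF, −78 °C; then 3, −78 °C; aq. NH4Cl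
Reagents that add atoms: none
Why: Lithium-enolate aldol addition is fast at −78 °C and does not enolise the aldehyde, and the two new centres need no control because C5 is oxidised next and C4 becomes a ring sp2 carbon.

**Step 4**
Reactants: 6 (6S)-7-[(tert-butyldimethylsilyl)oxy]-5-hydroxy-4,6-dimethylheptan-3-one
Product: 7 (6S)-7-[(tert-butyldimethylsilyl)oxy]-4,6-dimethylheptane-3,5-dione (C4 epimers and enol forms)
Conditions: Dess–Martin periodinane, NaHCO3, CH2Cl2, 0 °C → rt
Reagents that add atoms: none
Why: Dess–Martin oxidation of a β-hydroxy ketone to the β-diketone runs without base, and the diketone enolises towards C4 between the carbonyls, which leaves the C6 centre configurationally intact.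

**Step 5**
Reactants: 8 methyl hexanoate
Product: 9 N-methoxy-N-methylhexanamide
Conditions: MeNH(OMe)·HCl, i-PrMgCl, THF, −20 → 0 °C
Reagents that add atoms: N,O-dimethylhydroxylamine hydrochloride, CNOC.Cl
Why: Weinreb amide formation from a methyl ester with the magnesium amide, chosen because acylation with this amide stops at a chelated tetrahedral adduct and therefore needs only one equivalent of the valuable dianion in step 6.

**Step 6**
Reactants: 7 (6S)-7-[(tert-butyldimethylsilyl)oxy]-4,6-dimethylheptane-3,5-dione; 9 N-methoxy-N-methylhexanamide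
Product: 11 (2S)-1-[(tert-butyldimethylsilyl)oxy]-2,4,6-trimethyldodecane-3,5,7-trione (C4/C6 epimers and enol forms), via dilithium dienediolate 10 (not isolated)
Conditions: LiN(i-Pr)2 (2.1 equiv), THF, −78 → −40 °C; then 9 (1.1 equiv), −78 → −10 °C; aq. NH4Cl
Reagents that add atoms: none
Why: Harris-type terminal C-acylation of a β-diketone dianion, in which the second deprotonation should occur kinetically at the unhindered ethyl CH2 and not at the hindered stereogenic methine, the dianion reacts at that terminal carbon, and the triketone is released only on quench.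

**Step 7**
Reactants: 11 (2S)-1-[(tert-butyldimethylsilyl)oxy]-2,4,6-trimethyldodecane-3,5,7-trione
Product: 12 (S)-2-{1-[(tert-butyldimethylsilyl)oxy]propan-2-yl}-3,5-dimethyl-6-pentyl-4H-pyran-4-one
Conditions: PPh3, CCl4, THF, rt
Reagents that add atoms: none
Why: Cyclodehydration of the 1,3,5-triketone by addition–elimination of one terminal enol oxygen onto the phosphonium-activated enol of the other terminal carbonyl, a mild method used for epimerisable polypropionate pyranones, can give only one 4-pyranone and does not touch the side-chain centre.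

**Step 8**
Reactants: 12 (S)-2-{1-[(tert-butyldimethylsilyl)oxy]propan-2-yl}-3,5-dimethyl-6-pentyl-4H-pyran-4-one
Product: 13 (S)-2-(1-hydroxypropan-2-yl)-3,5-dimethyl-6-pentyl-4H-pyran-4-one
Conditions: HF·pyridine, pyridine, THF, 0 °C → rt
Reagents that add atoms: none
Why: Fluoride cleavage of the primary silyl ether under buffered, non-basic conditions leaves the pyranone and the adjacent C–H untouched.

**Step 9**
Reactants: 13 (S)-2-(1-hydroxypropan-2-yl)-3,5-dimethyl-6-pentyl-4H-pyran-4-one
Product: 14 (R)-2-(3,5-dimethyl-4-oxo-6-pentyl-4H-pyran-2-yl)propanal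
Conditions: Dess–Martin periodinane, NaHCO3, CH2Cl2, 0 °C; filtered and used crude at once
Reagents that add atoms: none
Why: Buffered Dess–Martin oxidation gives the doubly activated aldehyde without base, chromatography or storage, so its α-centre should survive; the descriptor changes from S to R only because CHO outranks the pyranone carbon whereas CH2OH does not.

**Step 10**
Reactants: 14 (R)-2-(3,5-dimethyl-4-oxo-6-pentyl-4H-pyran-2-yl)propanal
Product: 15 (R)-2-(3,5-dimethyl-4-oxo-6-pentyl-4H-pyran-2-yl)propanoic acid
Conditions: NaClO2, NaH2PO4, 2-methylbut-2-ene, t-BuOH/H2O, 0 °C → rt; acid kept cold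
Reagents that add atoms: sodium chlorite, [Na+].[O-]Cl=O
Why: Pinnick chlorite oxidation at about pH 4 with an alkene as hypochlorite scavenger oxidises α-aryl-type aldehydes without enolisation, and the fully substituted pyranone offers no site for chlorination.

**Step 11**
Reactants: 15 (R)-2-(3,5-dimethyl-4-oxo-6-pentyl-4H-pyran-2-yl)propanoic acid
Product: 16 (R)-2-(3,5-dimethyl-4-oxo-6-pentyl-4H-pyran-2-yl)propanoyl chloride
Conditions: 1-chloro-N,N,2-trimethylprop-1-en-1-amine (1.05 equiv), CH2Cl2, 0 °C; concentrated and used directly
Reagents that add atoms: 1-chloro-N,N,2-trimethylprop-1-en-1-amine, CC(C)=C(Cl)N(C)C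
Why: Acid chloride formation with the Ghosez reagent is neutral and produces only an inert amide, so neither ketene formation (loss of the α-centre) nor chlorination at the pyranone carbonyl is expected.

**Step 12**
Reactants: 4 pentan-3-one; 17 propanoic acid
Product: 20 2,6-diethyl-3,5-dimethyl-4H-pyran-4-one, via 4-methylheptane-3,5-dione 18 (not isolated), via 4,6-dimethylnonane-3,5,7-trione 19 (not isolated)
Conditions: polyphosphoric acid, 17 (2.5 equiv), 95 °C
Reagents that add atoms: none
Why: Polyphosphoric acid promotes C-acylation of both α-carbons of the ketone by two molecules of the acid and then cyclodehydrates the symmetric triketone, a classical one-pot 4-pyranone synthesis.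

**Step 13**
Reactants: 20 2,6-diethyl-3,5-dimethyl-4H-pyran-4-one
Product: 22 rac-2-ethyl-6-(1-hydroxyethyl)-3,5-dimethyl-4H-pyran-4-one, via sodium dienolate 21 (not isolated)
Conditions: NaN(SiMe3)2 (1.0 equiv), THF, −78 °C; then (±)-3-phenyl-2-(phenylsulfonyl)oxaziridine, −78 °C; aq. NH4Cl
Reagents that add atoms: 3-phenyl-2-(phenylsulfonyl)oxaziridine, O=S(=O)(c1ccccc1)N1OC1c1ccccc1
Why: A 2-alkyl-4-pyranone is deprotonated at the lateral CH2 to a vinylogous enolate that reacts with electrophiles at that carbon, so Davis hydroxylation of the sodium enolate should give the carbinol, and one equivalent of base on the symmetric pyranone limits reaction to one ethyl group.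

**Step 14**
Reactants: 22 rac-2-ethyl-6-(1-hydroxyethyl)-3,5-dimethyl-4H-pyran-4-one
Product: 23 rac-2-(1-chloroethyl)-6-ethyl-3,5-dimethyl-4H-pyran-4-one
Conditions: SOCl2, CH2Cl2, 0 °C → rt; used promptly
Reagents that add atoms: thionyl chloride, O=S(Cl)Cl
Why: Chlorodehydroxylation of the activated, benzylic-type carbinol with thionyl chloride is the reaction that converts hydroxymethyl-4-pyranones into chloromethyl-4-pyranones without touching the ring carbonyl, and a racemic product is what the next step requires.

**Step 15**
Reactants: 16 (R)-2-(3,5-dimethyl-4-oxo-6-pentyl-4H-pyran-2-yl)propanoyl chloride; 23 rac-2-(1-chloroethyl)-6-ethyl-3,5-dimethyl-4H-pyran-4-one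
Product: 24 (2R,4R)-2-(3,5-dimethyl-4-oxo-6-pentyl-4H-pyran-2-yl)-4-(6-ethyl-3,5-dimethyl-4-oxo-4H-pyran-2-yl)pentan-3-one (CNP0268096.1)
Conditions: NiCl2(dme) (10 mol %; dme = 1,2-dimethoxyethane), one antipode of 2,2'-(propane-2,2-diyl)bis(4-phenyl-4,5-dihydrooxazole) (22 mol %), Mn powder (3 equiv), 2,6-dimethylbenzoic acid (0.75 equiv), 3 Å MS, DMA/THF (3:7), 20 °C; 23 in excess (1.5 equiv); neutral work-up
Reagents that add atoms: none
Why: Zerovalent nickel bearing the chiral bis(oxazoline) inserts into the C–Cl bond of 16 to give an acyl–nickel chloride, while low-valent (monovalent) nickel abstracts chlorine from 23 to give a planar 1-(pyranon-2-yl)ethyl radical delocalised over ring C2, C3 and the C4 carbonyl oxygen; capture of this radical at nickel and C(acyl)–C(sp3) reductive elimination give the ketone, and manganese returns the catalyst to its low-valent state. The closest known reaction is the nickel/bis(oxazoline)/manganese enantioconvergent reductive coupling of acid chlorides with racemic 1-arylethyl chlorides to α-aryl-α-methyl ketones, here with the pyranon-2-yl group in the role of the aryl group and with an acyl partner that already carries an α-stereocentre. No ring is closed; only the C3–C4 bond of the pentan-3-one linker is formed. The new C4 centre is set by the ligand, both antipodes of 23 converging through the common radical, whereas C2 is carried over from 16 unchanged because neither base nor enolate is present. The step needs catalyst-controlled facial selectivity that overrides the resident C2 centre, and cross-coupling over homocoupling; the first is secured by the choice of ligand antipode, the second by the different activation modes of the two chlorides (two-electron oxidative addition against halogen abstraction), assisted by the benzoic acid additive and the excess of 23.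

**Compound list**
1 | methyl (S)-3-hydroxy-2-methylpropanoate | COC(=O)[C@@H](C)CO | starting material
2 | methyl (S)-3-[(tert-butyldimethylsilyl)oxy]-2-methylpropanoate | COC(=O)[C@@H](C)CO[Si](C)(C)C(C)(C)C | intermediate
3 | (S)-3-[(tert-butyldimethylsilyl)oxy]-2-methylpropanal | O=C[C@@H](C)CO[Si](C)(C)C(C)(C)C | intermediate
4 | pentan-3-one | CCC(=O)CC | starting material
5 | lithium enolate of pentan-3-one (not isolated) | [Li+].CC=C([O-])CC | intermediate
6 | (6S)-7-[(tert-butyldimethylsilyl)oxy]-5-hydroxy-4,6-dimethylheptan-3-one | CCC(=O)C(C)C(O)[C@@H](C)CO[Si](C)(C)C(C)(C)C | intermediate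
7 | (6S)-7-[(tert-butyldimethylsilyl)oxy]-4,6-dimethylheptane-3,5-dione | CCC(=O)C(C)C(=O)[C@@H](C)CO[Si](C)(C)C(C)(C)C | intermediate
8 | methyl hexanoate | CCCCCC(=O)OC | starting material
9 | N-methoxy-N-methylhexanamide | CCCCCC(=O)N(C)OC | intermediate
10 | dilithium dienediolate of 7 (not isolated) | [Li+].[Li+].CC=C([O-])C(C)=C([O-])[C@@H](C)CO[Si](C)(C)C(C)(C)C | intermediate
11 | (2S)-1-[(tert-butyldimethylsilyl)oxy]-2,4,6-trimethyldodecane-3,5,7-trione | CCCCCC(=O)C(C)C(=O)C(C)C(=O)[C@@H](C)CO[Si](C)(C)C(C)(C)C | intermediate
12 | (S)-2-{1-[(tert-butyldimethylsilyl)oxy]propan-2-yl}-3,5-dimethyl-6-pentyl-4H-pyran-4-one | CCCCCc1oc([C@@H](C)CO[Si](C)(C)C(C)(C)C)c(C)c(=O)c1C | intermediate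
13 | (S)-2-(1-hydroxypropan-2-yl)-3,5-dimethyl-6-pentyl-4H-pyran-4-one | CCCCCc1oc([C@@H](C)CO)c(C)c(=O)c1C | intermediate
14 | (R)-2-(3,5-dimethyl-4-oxo-6-pentyl-4H-pyran-2-yl)propanal | CCCCCc1oc([C@@H](C)C=O)c(C)c(=O)c1C | intermediate
15 | (R)-2-(3,5-dimethyl-4-oxo-6-pentyl-4H-pyran-2-yl)propanoic acid | CCCCCc1oc([C@@H](C)C(=O)O)c(C)c(=O)c1C | intermediate
16 | (R)-2-(3,5-dimethyl-4-oxo-6-pentyl-4H-pyran-2-yl)propanoyl chloride | CCCCCc1oc([C@@H](C)C(Cl)=O)c(C)c(=O)c1C | intermediate
17 | propanoic acid | CCC(=O)O | starting material
18 | 4-methylheptane-3,5-dione (not isolated) | CCC(=O)C(C)C(=O)CC | intermediate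
19 | 4,6-dimethylnonane-3,5,7-trione (not isolated) | CCC(=O)C(C)C(=O)C(C)C(=O)CC | intermediate
20 | 2,6-diethyl-3,5-dimethyl-4H-pyran-4-one | CCc1oc(CC)c(C)c(=O)c1C | intermediate
21 | sodium dienolate of 20 (2-ethylidene-2H-pyran-4-olate, not isolated) | [Na+].CC=C1OC(CC)=C(C)C([O-])=C1C | intermediate
22 | rac-2-ethyl-6-(1-hydroxyethyl)-3,5-dimethyl-4H-pyran-4-one | CCc1oc(C(C)O)c(C)c(=O)c1C | intermediate
23 | rac-2-(1-chloroethyl)-6-ethyl-3,5-dimethyl-4H-pyran-4-one | CCc1oc(C(C)Cl)c(C)c(=O)c1C | intermediate
24 | (2R,4R)-2-(3,5-dimethyl-4-oxo-6-pentyl-4H-pyran-2-yl)-4-(6-ethyl-3,5-dimethyl-4-oxo-4H-pyran-2-yl)pentan-3-one | CCCCCc1oc([C@@H](C)C(=O)[C@H](C)c2oc(CC)c(C)c(=O)c2C)c(C)c(=O)c1C | target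

**Step count**
Total: 15 steps. Longest linear sequence: 11 steps (steps 1, 2, 3, 4, 6, 7, 8, 9, 10, 11 and 15, from the Roche ester).

**Steps most likely to fail**

Step 15. The acyl–nickel species from the α-branched acid chloride may lose CO, the pyranonyl chloride may homocouple, the catalyst may fail to override the resident C2 centre, and the doubly activated product may epimerise during work-up. The fallback sets out from aldehyde 14 and pyranone 20 and returns to the route at 24. The lithium dienolate of 20 (LiN(SiMe3)2, THF, −78 °C) would be added to 14 in a lateral (vinylogous) aldol reaction to give 2-(3,5-dimethyl-4-oxo-6-pentyl-4H-pyran-2-yl)-4-(6-ethyl-3,5-dimethyl-4-oxo-4H-pyran-2-yl)pentan-3-ol F1 as a mixture at the carbinol and ethyl-pyranone-side carbons. Buffered Dess–Martin oxidation would then give 24 together with its C4 epimer, to be separated by chromatography; in this variant C4 is under substrate control only.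

Step 6. The second deprotonation may occur in part at the stereogenic methine, which would lead to epimerisation or β-elimination of the silyloxy group, and the hindered secondary carbanion may acylate sluggishly. The fallback sets out from aldehyde 3 and pentan-3-one 4 and returns at triketone 11, avoiding a diketone dianion. The lithium enolate of 4 would be added to hexanal to give 5-hydroxy-4-methyldecan-3-one F2. Two equivalents of LiN(i-Pr)2 would convert F2 into its alkoxide–enolate (deprotonation at the ethyl CH2), which would add to 3 to give (2S)-1-[(tert-butyldimethylsilyl)oxy]-3,7-dihydroxy-2,4,6-trimethyldodecan-5-one F3. Double Dess–Martin oxidation of F3 would then give 11.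

Step 13. Oxygen transfer to the vinylogous enolate may be inefficient, through addition of the enolate to the sulfonimine by-product, further oxidation of the carbinol, or attack at ring C3. The fallback sets out from pyranone 20 and returns at chloride 23. Radical bromination of excess 20 (N-bromosuccinimide, AIBN, PhCF3, 80 °C) at the conjugated secondary CH2 would give rac-2-(1-bromoethyl)-6-ethyl-3,5-dimethyl-4H-pyran-4-one F4, and halide exchange with LiCl in acetone would give 23.

**Further compounds**
F1 | step 15 | 2-(3,5-dimethyl-4-oxo-6-pentyl-4H-pyran-2-yl)-4-(6-ethyl-3,5-dimethyl-4-oxo-4H-pyran-2-yl)pentan-3-ol (pentyl-side centre as in 14) | CCCCCc1oc([C@@H](C)C(O)C(C)c2oc(CC)c(C)c(=O)c2C)c(C)c(=O)c1C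
F2 | step 6 | 5-hydroxy-4-methyldecan-3-one | CCCCCC(O)C(C)C(=O)CC
F3 | step 6 | (2S)-1-[(tert-butyldimethylsilyl)oxy]-3,7-dihydroxy-2,4,6-trimethyldodecan-5-one | CCCCCC(O)C(C)C(=O)C(C)C(O)[C@@H](C)CO[Si](C)(C)C(C)(C)C
F4 | step 13 | rac-2-(1-bromoethyl)-6-ethyl-3,5-dimethyl-4H-pyran-4-one | CCc1oc(C(C)Br)c(C)c(=O)c1C
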